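If slow addition were to leave noon, midnight and autumn level with dawn, the delay it causes would have to be too short for the target curve to show. The earlier runs tell how short that is.

| flask | starting material | reagent | remark | time |
|---|---|---|---|---|
| north-west | 0.020 M | 0.019 M | run made earlier |  |
| north-east | 0.020 M | 0.0095 M | run made earlier |  |
| south | 0.020 M | 0.014 M | run made earlier |  |
| noon | 0.020 M (fed, over 6.0 h) | 0.0190 M | all else is in the flask from the start; the feed brings no volume worth counting | 30 h |
| midnight | 0.020 M | 0.0190 M (in portions, 3, over 6.0 h) | first portion at the start, last at 6.0 h | 30 h |
| dawn | 0.020 M | 0.0190 M | everything together at the start | 30 h |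
| autumn | 0.020 M | 0.0190 M (fed, over 6.0 h) | all else is in the flask from the start; the feed brings no volume worth counting | 30 h |

| run | time / h | target / % | starting material / % |
|---|---|---|---|
| north-west | 1.33 | 1 | 98 |
| north-west | 4.00 | 0 | 100 |
| north-west | 6.00 | 3 | 99 |
| north-west | 10.0 | 2 | 98 |
| north-west | 15.0 | 3 | 97 |
| north-west | 20.0 | 12 | 89 |
| north-east | 2.50 | 1 | 102 |
| north-east | 8.00 | 0 | 101 |
| north-east | 12.0 | 1 | 101 |
| north-east | 20.0 | 0 | 97 |
| north-east | 30.0 | 5 | 99 |
| north-east | 40.0 | 9 | 94 |
| south | 2.50 | 0 | 98 |
| south | 8.00 | 1 | 99 |
| south | 12.0 | 0 | 99 |
| south | 20.0 | 0 | 97 |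
| south | 30.0 | 11 | 86 |
| south | 40.0 | 33 | 67 |

(standard deviation of a reading: 1.5 percentage points)

- the analysis behind the earlier runs scatters by 1.5 percentage points, standard deviation

- which flask leads in amount of target, in percent of the starting material charged ("all alike" within 1.5 percentage points) (noon / midnight / dawn / autumn / all alike)
- how much target is there at the end, in percent of the starting material charged: noon
- how much target is there at the end, in percent of the starting material charged: midnight
- how much target is there at the end, in percent of the starting material charged: dawn
- how much target is there at the end, in percent of the starting material charged: autumn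

The curves show a long lag and then a fast rise, as autocatalysis does. The better variable is therefore a, the fraction of starting material left, through its odds o, spent over left. Reagent is the limiting reagent, and W is its charge minus the starting material spent, assuming one is used per one. In south, o grows at g = 0.111 h⁻¹ between 30.0 h and 40.0 h, while W averages 0.00930 M. The reading κ = g/W = 0.198 L mol⁻¹ min⁻¹, the odds growth constant per unit of reagent left, is the quantity carried forward.

Dawn has the north-west charge, so it starts from 89% left at 20.0 h, with W = 0.0168 M. Holding W there gives 52.3% left at the end. Using the mean of that W and the emptier final one gives 62.9% left. With that second pass, a delay moves the target by a(1−a)κW per hour, so the margin of 1.5 percentage points equals a delay of 0.411 h. As an estimate, reagent added over 6.0 h, steadily or in portions, delays midnight and autumn by roughly half that time, 3.00 h, which is longer than that. Noon, fed starting material instead, is taken to lag as well, by a delay not reckoned here. This reckoning therefore has dawn leading, not all alike.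

The forecast also chose dawn, with 52% for dawn, 39% for midnight, 39% for autumn and 35% for noon, “carrying north-west on from 12% at 20 h”. Its dawn figure stands above the 47.7% spent in the first pass here.

The flasks give dawn in the lead: dawn 43.1%, midnight 33.9%, autumn 33.9%, noon 22.6%.

    reagent ⇌ dormant form (K = 2.50, k = 0.00634 min⁻¹)
    starting material + reagent → target (k = 5.47 × 10⁻⁵ L mol⁻¹ min⁻¹)
    starting material + reagent + target → 2 target (k = 50.4 L² mol⁻² min⁻¹)
    target ⇌ isomer of the product (K = 1.50, k = 5.72 × 10⁻⁵ min⁻¹)

At 6.00 h, noon holds 0.0161% target against 0.0369% in autumn. With dawn's 56% left, W = 0.0102 M. The odds gap then reads as a delay of 3.35 h for autumn and 8.07 h for noon, which is longer than its feed.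

For dawn read at 2.0 d, the same two passes from 56% left give 12.5% and then 26.6% left. The computed flask holds 24.5%.

The earlier runs and the new flask were computed from invented constants.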